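**Assumption:** the target has no stereocentre, so it is achiral and "single enantiomer" simply means the compound as drawn; hexacosanoic acid and tyrosol are taken as commercially available.

**Retrosynthetic overview**
- The only strategic bond is the ester C(=O)–O bond; cutting it gives hexacosanoic acid and tyrosol, both commercial.
- No ring is formed in the route; the benzene ring comes in ready-made with tyrosol.
- The forward reaction is a chemoselective acid-catalysed esterification of the primary aliphatic hydroxyl, with the phenol left free and no protecting groups.

**Route**

Step 1
Reactants: 1 hexacosanoic acid (1.0 equiv); 2 4-(2-hydroxyethyl)phenol (tyrosol, 2.0 equiv)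
Product: 3 2-(4-hydroxyphenyl)ethyl hexacosanoate (target)
Conditions: TsOH·H2O (0.1 equiv), toluene, reflux, Dean–Stark trap, 12 h; then warm aq. NaHCO3 and water washes (remove TsOH and excess tyrosol), recrystallisation from EtOAc/hexane
Reagents that add atoms: none
Why: This is a Fischer esterification in which only the primary aliphatic hydroxyl is nucleophilic enough to attack the protonated acid (phenols are not esterified under these equilibrium conditions), azeotropic removal of water drives the reaction to completion, and no stereocentre is created.

**Compound list**
1 | hexacosanoic acid (cerotic acid) | CCCCCCCCCCCCCCCCCCCCCCCCCC(=O)O | starting material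
2 | 4-(2-hydroxyethyl)phenol (tyrosol) | OCCc1ccc(O)cc1 | starting material
3 | 2-(4-hydroxyphenyl)ethyl hexacosanoate | CCCCCCCCCCCCCCCCCCCCCCCCCC(=O)OCCc1ccc(O)cc1 | target

**Totals**
Total step count: 1
Longest linear sequence: 1 step

**Steps most likely to fail**
The route has a single step, so step 1 is the only one that can be ranked.

Step 1 risks: tyrosol is only sparingly soluble in toluene; unreacted C26 acid would co-crystallise with the waxy product if conversion is incomplete; and hot acid could cause some self-condensation of tyrosol or a trace of aryl ester.

Fallback for step 1 (protect–couple–deprotect instead of direct chemoselective esterification). It sets out from compound 2 and comes back to the route at compound 3. Tyrosol 2 is benzylated selectively at the more acidic phenol (BnBr, K2CO3, acetone, reflux; Williamson ether synthesis) to give 2-[4-(benzyloxy)phenyl]ethanol F1. The free primary alcohol of this is then coupled with acid 1 by Steglich esterification (DCC, cat. DMAP, CH2Cl2/THF, 40 °C) to give 2-[4-(benzyloxy)phenyl]ethyl hexacosanoate F2. Hydrogenolysis of the benzyl ether (H2, 1 atm, 10% Pd/C, THF/EtOAc, 40 °C) leaves the homobenzylic ester untouched and delivers 3.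

**Further compounds**
F1 | step 1 | 2-[4-(benzyloxy)phenyl]ethanol | OCCc1ccc(OCc2ccccc2)cc1
F2 | step 1 | 2-[4-(benzyloxy)phenyl]ethyl hexacosanoate | CCCCCCCCCCCCCCCCCCCCCCCCCC(=O)OCCc1ccc(OCc2ccccc2)cc1
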